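## Retrosynthetic overview

- The strategy rests on the two adjacent tertiary carbinols of the cyclopentene-trione: C4 (OH plus the 4-methylpent-3-enoyl ketone) and C5 (OH plus prenyl), with the hydroxyls cis. Returning ring carbon C3 from C4 to the side-chain carbonyl carbon (a retro-1,2-acyl shift) enlarges the ring to a 2-isovalerylcyclohexane-1,3,5-trione. Its non-enolisable C5 ketone lies between two identical C(OH)(prenyl) carbons, and the cis form is meso, so the side-chain keto carbon and the C5 carbinol of the target are enantiotopic twins.
- The forward key event is therefore a six-to-five α-ketol ring contraction run as an enantiotopic-group-selective step on an achiral diol; everything before it is achiral or racemic.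
- The meso diol comes from the benzene ring of phloroglucinol: C-acylation, double C-prenylation, hydroxylative dearomatisation, then a hydroxyl-directed second hydroxylation. The cis isomer is sorted and masked as a bridging B-phenyl boronate.
- Ring order: the six-membered carbocycle is bought as an arene, bridged for a time by O–B–O (bicyclo[3.3.1]), unbridged, and contracted to the five-membered ring in the last step.

Key step: step 7

Remark: the β-triketone is drawn in one enol form throughout (its tautomers interconvert freely). The ligand enantiomer in step 7 is chosen to deliver (4S,5S)-11, with the sense checked in the first run.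

## Route

Step 1
Reactants: 1 phloroglucinol; 2 isovaleryl chloride
Product: 3 phlorisovalerophenone, 1-(2,4,6-trihydroxyphenyl)-3-methylbutan-1-one
Conditions: AlCl3 (3.5 equiv), PhNO2/CH2Cl2, 0 °C to 40 °C; then ice/1 M HCl
Reagents that add atoms: none
Why: Friedel–Crafts C-acylation of the highly activated arene, in which the aluminium-chelated first acyl group deactivates the ring against a second acylation and any O-acyl material undergoes Fries rearrangement under the same conditions.

Step 2
Reactants: 3 phlorisovalerophenone; 4 prenyl bromide (2.0 equiv)
Product: 5 deoxyhumulone, 1-[2,4,6-trihydroxy-3,5-bis(3-methylbut-2-en-1-yl)phenyl]-3-methylbutan-1-one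
Conditions: NaOMe (2.0 equiv), MeOH, 0 °C, slow addition of 4; aqueous work-up at pH 3; chromatography
Reagents that add atoms: none
Why: C-alkylation (SN2 at the primary allylic bromide) of the ambident acylphloroglucinol phenolate at its two free ring carbons, with methanol hydrogen-bonding the phenolate oxygens to favour C- over O-alkylation and the mono-, geminal di- and tri-prenylated by-products removed by chromatography.

Step 3
Reactants: 5 deoxyhumulone
Product: 6 racemic humulone, 3,5,6-trihydroxy-4,6-bis(3-methylbut-2-enyl)-2-(3-methylbutanoyl)cyclohexa-2,4-dien-1-one
Conditions: O2 (1 atm), Pb(OAc)2·3H2O (1 equiv), MeOH, rt; then dil. H2SO4/Et2O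
Reagents that add atoms: dioxygen O=O
Why: Hydroxylative dearomatisation in which the lead(II) phenolate takes up oxygen at one of the two equivalent prenyl-bearing ring carbons and the sparingly soluble lead salt of the product is shielded from over-oxidation; the C6 centre is left racemic on purpose because the next hydroxylation makes C4 and C6 mirror-related.

Step 4
Reactants: 6 racemic humulone
Product: 7 4-hydroxyhumulone, 4,6-dihydroxy-2-(1-hydroxy-3-methylbutylidene)-4,6-bis(3-methylbut-2-enyl)cyclohexane-1,3,5-trione, crude, the cis (meso) diol expected to predominate over the racemic trans diol
Conditions: VO(acac)2 (5 mol%), anhydrous t-BuOOH (1.0 equiv, decane), CH2Cl2, −20 °C, Ar, dark; cold filtration through oxalic-acid-washed silica; carried on at once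
Reagents that add atoms: tert-butyl hydroperoxide CC(C)(C)OO
Why: Hydroxyl-directed, vanadium-catalysed alkyl hydroperoxide oxygen transfer of the allylic-alcohol epoxidation type, in which the vanadium(V) alkoxide of the tertiary C6 hydroxyl should deliver oxygen to C4 of the electron-rich C4=C5 enol on its own face while the enol collapses to the C5 ketone, so the new hydroxyl is cis to the C6 hydroxyl, the prenyl alkenes (no allylic hydroxyl) and the acyl-bearing C2 are expected to stay untouched, and the absence of base at low temperature keeps the α-ketol shift of the product dormant.

Step 5
Reactants: 7 4-hydroxyhumulone (crude); 8 phenylboronic acid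
Product: 9 bridged B-phenyl boronate of the cis-diol, (1R,5S)-7-(1-hydroxy-3-methylbutylidene)-1,5-bis(3-methylbut-2-en-1-yl)-3-phenyl-2,4-dioxa-3-borabicyclo[3.3.1]nonane-6,8,9-trione (meso)
Conditions: PhB(OH)2 (1.0 equiv), MgSO4, CH2Cl2, −20 to 0 °C; filtration; flash chromatography
Reagents that add atoms: none
Why: Dehydrative boronic ester formation in which only the cis-1,3-diol, with both hydroxyls axial, can span boron, so the trans-diol stays behind as polar, hydrolytically labile open or enol esters, and both α-ketol hydroxyls of the meso isomer are blocked alike, which switches off the 1,2-shift and gives a storable compound.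

Step 6
Reactants: 9 bridged B-phenyl boronate
Product: 10 meso diol, (4R,6S)-4,6-dihydroxy-2-(1-hydroxy-3-methylbutylidene)-4,6-bis(3-methylbut-2-enyl)cyclohexane-1,3,5-trione
Conditions: pinacol (1.0 equiv), CH2Cl2, −20 to 0 °C; cold solution used at once (pinacol phenylboronate left in as a spectator or stripped by a quick cold pass through acid-washed silica)
Reagents that add atoms: none
Why: Boronic ester transesterification driven by the stability of the five-membered pinacol ester over the bridge between two electron-poor tertiary alkoxides, run without acid, base or metal so that the diol is released unrearranged with both stereocentres untouched.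

Step 7
Reactants: 10 meso diol
Product: 11 (4S,5S)-3,4,5-trihydroxy-4-(4-methylpent-3-enoyl)-2-(3-methylbutanoyl)-5-(3-methylbut-2-en-1-yl)cyclopent-2-en-1-one, (4S,5S)-humulinone, hydroxyls cis
Conditions: the appropriate enantiomer of [Cu(t-Bu-box)](SbF6)2 (30 mol%, raised towards 1 equiv if turnover stalls), 4 Å MS, CH2Cl2, −40 to −20 °C; cold aq. EDTA then 0.5 M HCl; chromatography on oxalic-acid-treated silica
Reagents that add atoms: none
Why: Proposed new method: the cationic copper(II) centre is expected to bind the non-enolisable C5 ketone oxygen and one flanking tertiary hydroxyl as a planar five-membered chelate, which sets that carbinol's prenyl group on one face of the C5=O plane and its ring bond C4–C3 on the other, overlapping with the carbonyl π*, so that the hydroxyl oxygen pushes (its proton passing to the former ketone oxygen) while acyl carbon C3 slides suprafacially from C4 to C5 and the carbinol carbon leaves the ring as the 4-methylpent-3-enoyl ketone. The closest known reaction types are chiral copper(II)–bisoxazoline and related Lewis-acid-catalysed enantioselective α-ketol (acyloin) rearrangements and the base- or metal-ion-promoted six-to-five contraction of hop α-acids, and the untested element is the use of such a shift to tell apart the two enantiotopic carbinols of a meso bis(α-ketol). The cyclopentene ring is closed by ring contraction, the new C3–C5 bond forming by formal 3-exo-trig attack of the migrating carbon on the ketone through a bicyclo[3.1.0]-like transition state, followed by loss of the old C3–C4 bond. The new carbinol centre (C4 of 11) is set by the chelate, since the ketone oxygen stays in the chelate plane and the migrating carbon arrives on the face opposite the axial prenyl groups, which makes the new hydroxyl cis to the surviving one, whose carbon is untouched and changes from R in 10 to S in 11 only through CIP priorities. The selectivity required is enantiotopic-group selection (collapse of the S-labelled carbinol of 10), for which the mirror-symmetric substrate offers two diastereomeric chelates, and the handedness of the ligand's quadrants decides whether the chelate that puts the flexible prenyl group, not the rigid triketone ring with its C3 carbonyl oxygen, next to a tert-butyl group is that of the S-carbinol. The ratio should be kinetic because the C5 ketone cannot enolise, the conjugated and strongly acidic cyclopentene-trione does not revert, and base-free cold conditions with the non-basic SbF6 counter-ion hold back the uncatalysed shift.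

## Compound list

1 | phloroglucinol (benzene-1,3,5-triol) | Oc1cc(O)cc(O)c1 | starting material
2 | isovaleryl chloride (3-methylbutanoyl chloride) | CC(C)CC(=O)Cl | starting material
3 | phlorisovalerophenone | CC(C)CC(=O)c1c(O)cc(O)cc1O | intermediate
4 | prenyl bromide (1-bromo-3-methylbut-2-ene) | CC(C)=CCBr | starting material
5 | deoxyhumulone | CC(C)CC(=O)c1c(O)c(CC=C(C)C)c(O)c(CC=C(C)C)c1O | intermediate
6 | racemic humulone | CC(C)CC(=O)C1=C(O)C(CC=C(C)C)=C(O)C(O)(CC=C(C)C)C1=O | intermediate
7 | 4-hydroxyhumulone, crude mixture of cis (meso) and trans (racemic) 4,6-diols | CC(C)CC(O)=C1C(=O)C(O)(CC=C(C)C)C(=O)C(O)(CC=C(C)C)C1=O | intermediate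
8 | phenylboronic acid | OB(O)c1ccccc1 | starting material
9 | (1R,5S)-bridged B-phenyl boronate of the cis-4,6-diol (2,4-dioxa-3-borabicyclo[3.3.1]nonane-6,8,9-trione, meso) | CC(C)CC(O)=C1C(=O)[C@]2(CC=C(C)C)OB(c3ccccc3)O[C@@](CC=C(C)C)(C2=O)C1=O | intermediate
10 | meso (4R,6S)-4,6-dihydroxy-4,6-diprenyl-2-isovalerylcyclohexane-1,3,5-trione (exocyclic enol form) | CC(C)CC(O)=C1C(=O)[C@@](O)(CC=C(C)C)C(=O)[C@@](O)(CC=C(C)C)C1=O | intermediate
11 | (4S,5S)-humulinone, CNP0320626.1 | CC(C)=CCC(=O)[C@]1(O)C(O)=C(C(=O)CC(C)C)C(=O)[C@]1(O)CC=C(C)C | target

## Step count and risks

Total step count: 7. Longest linear sequence: 7 steps (1 to 11).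

Steps most likely to fail:

1. Step 7. The chiral complex may discriminate the two enantiotopic carbinols incompletely. A proton-catalysed or uncatalysed shift may run beside the catalysed one. The shift may pass through the unchelated conformer with axial hydroxyls, which leads to the anti-diol. The triketone of substrate and product may hold the copper back. Fallback with known chemistry, setting out from 10: the diol is stirred with aqueous NaHCO3/MgSO4 and ether at 0 °C to rt, the base- and magnesium-promoted ring contraction known for hop acids. After chromatographic removal of the anti-diol diastereomer this should give racemic (4S*,5S*)-humulinone F1. Preparative chromatography of F1 on a chiral polysaccharide phase with an acidified eluent then resolves the enantiomers, and the route is rejoined at 11.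

2. Step 4. Oxygen transfer may stray to the prenyl alkenes, radical tert-butylperoxylation may compete, and vanadium may set off the ring contraction before the diol is masked. Fallback setting out from 6: the mono-potassium enolate (KHMDS, 1.0 equiv, THF, −78 °C) is hydroxylated with racemic 2-(phenylsulfonyl)-3-phenyloxaziridine and quenched with TFA at −78 °C (Davis oxidation). This reagent is enolate-selective and leaves alkenes alone, and approach anti to the larger C6 prenyl group should favour the cis-diol. The route is rejoined at 7, and the boronate step then sorts cis from trans as before. This fallback makes no compound outside the list (F0).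

3. Step 6. Exchange at the hindered bridged boronate may be so slow that it needs temperatures at which the free diol rearranges without control, and left-over diol or boron species may compete for copper. Fallback setting out from 7: the boron detour (steps 5 and 6) is dropped and crude 7 is submitted directly to the conditions of step 7. The trans-diol impurity can only give the anti-diol diastereomer, which is removed by chromatography of the product on acid-treated silica. The route is rejoined at 11, and no compound outside the list is made (F0).

Further compounds
F1 | step 7 | racemic (4S*,5S*)-humulinone (1:1 mixture of 11 and its enantiomer) | CC(C)=CCC(=O)[C@]1(O)C(O)=C(C(=O)CC(C)C)C(=O)[C@]1(O)CC=C(C)C.CC(C)=CCC(=O)[C@@]1(O)C(O)=C(C(=O)CC(C)C)C(=O)[C@@]1(O)CC=C(C)C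
F0 | step 4 | none | none
F0 | step 6 | none | none
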